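**Retrosynthetic overview**

1. Numbering: ring A is the ten-membered carbocycle C1 (alkene CH) to C10 (alkene C bearing C14O2Me); C4 carries C15H2OH, C6 the lactone oxygen, C7 carries C11(=C13H2)–C12(=O) (γ-lactone, ring B), and C8 the (R)-2-methylbutanoate. The route rests on the ring bond C9–C10, which joins a CH2 without stereocentre to the sp2 carbon C10, so ring A can be closed there last with C4, C6, C7, C8 and ring B in place.
2. C9–C10: nickel-electrocatalytic decarboxylative alkenylation of a seco N-acyloxyphthalimide (carboxyl carbon C16 on C9) with the (Z)-iodoenoate at C10; C1=C10 comes from an iodo-Wittig reaction on a C1 aldehyde.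
3. C8–O: Mitsunobu esterification with inversion, because the C7–C8 Barbier allylation of a 3-(bromomethyl)butenolide delivers the 6,7-trans, 8S alcohol.
4. The butenolide comes from a Morita–Baylis–Hillman adduct (C7–C11), and C4 from trans-alkylation of the D-glutamate-derived lactone (C3–C4). Ring order: ring B (step 10), then ring A (step 20).

Key step: step 20

Remarks on the chemistry:
- O15 is carried as its TBDPS ether, so that the C6 and C16 silyl ethers can be removed in its presence; the key-step product is therefore the 15-O-TBDPS ether.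
- Iodide 4 and aldehyde 17 are taken as catalogue compounds (4 is otherwise one step from 3-[(4-methoxybenzyl)oxy]propan-1-ol with I2, PPh3, imidazole).
- The (R) configuration of the 2-methylbutanoate is read from the target SMILES.

**Route**

Step 1
Reactants: 1 (R)-5-oxotetrahydrofuran-2-carboxylic acid
Product: 2 (R)-5-(hydroxymethyl)dihydrofuran-2(3H)-one
Conditions: BH3·SMe2, THF, 0 °C to rt; MeOH quench
Reagents that add atoms: none
Why: Chemoselective borane reduction takes the carboxylic acid through its acyloxyborane much faster than the lactone and does not touch the C6 stereocentre.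

Step 2
Reactants: 2 (R)-5-(hydroxymethyl)dihydrofuran-2(3H)-one
Product: 3 (R)-5-[(trityloxy)methyl]dihydrofuran-2(3H)-one
Conditions: TrCl, Et3N, DMAP (cat.), CH2Cl2, rt
Reagents that add atoms: trityl chloride, ClC(c1ccccc1)(c1ccccc1)c1ccccc1
Why: Tritylation of the only hydroxyl installs the bulky CH2OTr group that shields one face of the lactone enolate in step 3.

Step 3
Reactants: 3 trityl lactone; 4 1-[(3-iodopropoxy)methyl]-4-methoxybenzene
Product: 6 (3S,5R)-3-{3-[(4-methoxybenzyl)oxy]propyl}-5-[(trityloxy)methyl]dihydrofuran-2(3H)-one, via lithium enolate 5 (not isolated)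
Conditions: LiN(iPr)2, THF, −78 °C; then 4, DMPU, −78 to −40 °C
Reagents that add atoms: none
Why: Lactone enolate alkylation in which the iodide attacks the face anti to the CH2OTr group on C6, so C4 is set trans to it (3S) by 1,3-induction across the five-membered ring.

Step 4
Reactants: 6 alkylated lactone
Product: 7 (2R,4S)-4-(hydroxymethyl)-7-[(4-methoxybenzyl)oxy]-1-(trityloxy)heptan-2-ol
Conditions: LiBH4, THF, 0 °C to rt
Reagents that add atoms: none
Why: Hydride reduction of the lactone opens it to the O15/O6 diol without affecting the ethers or the two stereocentres.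

Step 5
Reactants: 7 diol
Product: 8 (2R,4S)-4-{[(tert-butyldiphenylsilyl)oxy]methyl}-7-[(4-methoxybenzyl)oxy]-1-(trityloxy)heptan-2-ol
Conditions: TBDPSCl, imidazole, CH2Cl2, 0 °C
Reagents that add atoms: tert-butyl(chloro)diphenylsilane, CC(C)(C)[Si](Cl)(c1ccccc1)c1ccccc1
Why: Silylation with the bulky chlorosilane is selective for the primary C15 hydroxyl over the flanked secondary C6 hydroxyl.

Step 6
Reactants: 8 mono-silyl ether
Product: 9 (2R,4S)-2-[(tert-butyldimethylsilyl)oxy]-4-{[(tert-butyldiphenylsilyl)oxy]methyl}-7-[(4-methoxybenzyl)oxy]-1-(trityloxy)heptane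
Conditions: TBSOTf, 2,6-lutidine, CH2Cl2, −78 to 0 °C
Reagents that add atoms: tert-butyldimethylsilyl trifluoromethanesulfonate, CC(C)(C)[Si](C)(C)OS(=O)(=O)C(F)(F)F
Why: Silyl triflate silylation protects the secondary O6 with a group that acid later removes in the presence of the primary TBDPS ether.

Step 7
Reactants: 9 trityl ether
Product: 10 (2R,4S)-2-[(tert-butyldimethylsilyl)oxy]-4-{[(tert-butyldiphenylsilyl)oxy]methyl}-7-[(4-methoxybenzyl)oxy]heptan-1-ol
Conditions: TsOH·H2O (cat.), MeOH–CH2Cl2, 0 °C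
Reagents that add atoms: none
Why: Acid-catalysed methanolysis removes the trityl group through the stabilised trityl cation under conditions too mild for the secondary TBS, primary TBDPS and PMB ethers.

Step 8
Reactants: 10 primary alcohol
Product: 11 (2R,4S)-2-[(tert-butyldimethylsilyl)oxy]-4-{[(tert-butyldiphenylsilyl)oxy]methyl}-7-[(4-methoxybenzyl)oxy]heptanal
Conditions: Dess–Martin periodinane, NaHCO3, CH2Cl2, 0 °C to rt
Reagents that add atoms: none
Why: Dess–Martin oxidation gives the α-silyloxy aldehyde (C7) under buffered, non-basic conditions that should not epimerise C6.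

Step 9
Reactants: 11 aldehyde; 12 methyl acrylate
Product: 13 methyl (4R,6S)-4-[(tert-butyldimethylsilyl)oxy]-6-{[(tert-butyldiphenylsilyl)oxy]methyl}-3-hydroxy-9-[(4-methoxybenzyl)oxy]-2-methylidenenonanoate (both C3 epimers)
Conditions: DABCO, methyl acrylate (excess), MeOH (trace), rt
Reagents that add atoms: none
Why: Morita–Baylis–Hillman reaction forms C7–C11 and brings in C12 and C13, and the new carbinol centre at C7 is of no consequence because C7 becomes sp2 in step 11.

Step 10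
Reactants: 13 Baylis–Hillman adduct
Product: 15 (5R)-5-[(2S)-2-{[(tert-butyldiphenylsilyl)oxy]methyl}-5-[(4-methoxybenzyl)oxy]pentyl]-4-hydroxy-3-methylidenedihydrofuran-2(3H)-one (both C4 epimers), via dihydroxy ester 14 (not isolated)
Conditions: TsOH·H2O (0.3 equiv), MeOH, rt; then toluene, 40 °C
Reagents that add atoms: none
Why: Acidic methanolysis cleaves the secondary TBS ether far faster than the primary TBDPS ether, and the freed γ-hydroxy ester lactonises to the γ-lactone, ring B.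

Step 11
Reactants: 15 hydroxy lactone
Product: 16 (5R)-3-(bromomethyl)-5-[(2S)-2-{[(tert-butyldiphenylsilyl)oxy]methyl}-5-[(4-methoxybenzyl)oxy]pentyl]furan-2(5H)-one
Conditions: NBS, Me2S, CH2Cl2, −20 °C to rt
Reagents that add atoms: N-bromosuccinimide, O=C1CCC(=O)N1Br
Why: Corey–Kim bromination of the Baylis–Hillman-type alcohol proceeds with allylic transposition (SN2') to the conjugated 3-(bromomethyl)butenolide, so both C7 epimers converge and C6 is not touched.

Step 12
Reactants: 16 bromomethyl butenolide; 17 3-[(tert-butyldimethylsilyl)oxy]propanal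
Product: 18 (4R,5R)-4-[(1S)-3-[(tert-butyldimethylsilyl)oxy]-1-hydroxypropyl]-5-[(2S)-2-{[(tert-butyldiphenylsilyl)oxy]methyl}-5-[(4-methoxybenzyl)oxy]pentyl]-3-methylidenedihydrofuran-2(3H)-one
Conditions: Zn dust, THF–saturated aqueous NH4Cl, 0 °C to rt
Reagents that add atoms: none
Why: Zinc Barbier allylation in which the allylzinc reacts at C7 anti to the C6 side chain (trans-lactone) and, with its ring-locked geometry (C6 trans to C13H2Zn) in a Zimmerman–Traxler chair, gives the 7,8-anti adduct, i.e. the 8S alcohol with the α-methylene lactone formed at the same time.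

Step 13
Reactants: 18 8S alcohol; 19 (R)-2-methylbutanoic acid
Product: 20 (1R)-3-[(tert-butyldimethylsilyl)oxy]-1-{(2R,3S)-2-[(2S)-2-{[(tert-butyldiphenylsilyl)oxy]methyl}-5-[(4-methoxybenzyl)oxy]pentyl]-4-methylidene-5-oxooxolan-3-yl}propyl (2R)-2-methylbutanoate
Conditions: PPh3, DIAD, toluene, 0 °C (betaine preformed); then 19 and 18, 0 °C to rt
Reagents that add atoms: none
Why: Mitsunobu esterification displaces the activated C8 oxygen by the carboxylate with SN2 inversion (8S to 8R), which corrects the Barbier outcome, and the acid keeps its α-centre because it is never activated as an acyl donor.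

Step 14
Reactants: 20 PMB ether
Product: 21 (1R)-3-[(tert-butyldimethylsilyl)oxy]-1-{(2R,3S)-2-[(2S)-2-{[(tert-butyldiphenylsilyl)oxy]methyl}-5-hydroxypentyl]-4-methylidene-5-oxooxolan-3-yl}propyl (2R)-2-methylbutanoate
Conditions: DDQ, CH2Cl2–pH 7 buffer, 0 °C to rt
Reagents that add atoms: none
Why: DDQ oxidises the electron-rich PMB ether (electron transfer, then hydrolysis of the oxocarbenium ion) and leaves silyl ethers, esters and the electron-poor alkene alone.

Step 15
Reactants: 21 C1 alcohol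
Product: 22 (1R)-3-[(tert-butyldimethylsilyl)oxy]-1-{(2R,3S)-2-[(2S)-2-{[(tert-butyldiphenylsilyl)oxy]methyl}-5-oxopentyl]-4-methylidene-5-oxooxolan-3-yl}propyl (2R)-2-methylbutanoate
Conditions: Dess–Martin periodinane, NaHCO3, CH2Cl2, 0 °C to rt
Reagents that add atoms: none
Why: Dess–Martin oxidation gives the C1 aldehyde under neutral conditions compatible with the α-methylene lactone and the C8 ester.

Step 16
Reactants: 22 C1 aldehyde; 23 methyl (triphenylphosphoranylidene)acetate
Product: 25 methyl (2Z,6S)-7-{(2R,3S)-3-[(1R)-3-[(tert-butyldimethylsilyl)oxy]-1-{[(2R)-2-methylbutanoyl]oxy}propyl]-4-methylidene-5-oxooxolan-2-yl}-6-{[(tert-butyldiphenylsilyl)oxy]methyl}-2-iodohept-2-enoate, via iodo ylide 24 (not isolated)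
Conditions: 23, NIS, CH2Cl2, −20 °C; then 22, −20 °C to rt
Reagents that add atoms: N-iodosuccinimide, O=C1CCC(=O)N1I
Why: Wittig olefination with the in situ iodinated stabilised ylide, which like stabilised ylides in general should place the ester trans to the C2 chain and hence iodine cis to C2, i.e. the (Z)-iodoenoate.

Step 17
Reactants: 25 iodoenoate TBS ether
Product: 26 methyl (2Z,6S)-6-{[(tert-butyldiphenylsilyl)oxy]methyl}-7-{(2R,3S)-3-[(1R)-3-hydroxy-1-{[(2R)-2-methylbutanoyl]oxy}propyl]-4-methylidene-5-oxooxolan-2-yl}-2-iodohept-2-enoate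
Conditions: HF·pyridine, pyridine, THF, 0 °C
Reagents that add atoms: none
Why: Buffered fluoride desilylation removes the primary TBS ether much faster than the bulkier primary TBDPS ether.

Step 18
Reactants: 26 C16 alcohol
Product: 28 (3R)-3-{(2R,3S)-2-[(2S,5Z)-2-{[(tert-butyldiphenylsilyl)oxy]methyl}-6-iodo-7-methoxy-7-oxohept-5-en-1-yl]-4-methylidene-5-oxooxolan-3-yl}-3-{[(2R)-2-methylbutanoyl]oxy}propanoic acid, via aldehyde 27 (not isolated)
Conditions: TEMPO (cat.), PhI(OAc)2, MeCN–H2O, rt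
Reagents that add atoms: water, O
Why: TEMPO/PhI(OAc)2 oxidation takes the primary alcohol through the aldehyde hydrate to the acid under near-neutral conditions that avoid β-elimination of the C8 ester.

Step 19
Reactants: 28 seco acid; 29 N-hydroxyphthalimide
Product: 30 1,3-dioxoisoindolin-2-yl (3R)-3-{(2R,3S)-2-[(2S,5Z)-2-{[(tert-butyldiphenylsilyl)oxy]methyl}-6-iodo-7-methoxy-7-oxohept-5-en-1-yl]-4-methylidene-5-oxooxolan-3-yl}-3-{[(2R)-2-methylbutanoyl]oxy}propanoate
Conditions: DIC, DMAP (cat.), CH2Cl2, 0 °C to rt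
Reagents that add atoms: none
Why: Carbodiimide (Steglich-type) coupling of the acid with N-hydroxyphthalimide gives the redox-active ester under mild conditions.

Step 20
Reactants: 30 seco (Z)-iodoenoate N-acyloxyphthalimide
Product: 31 methyl (1(10)E,4S,6R,7S,8R)-15-[(tert-butyldiphenylsilyl)oxy]-8-{[(2R)-2-methylbutanoyl]oxy}germacra-1(10),11(13)-dien-12,6-olid-14-oate (15-O-TBDPS ether of the target)
Conditions: NiCl2(glyme) (30 mol%), 2,2'-bipyridine (30 mol%), AgNO3 (30 mol%), nBu4NPF6, NMP, Zn anode, reticulated vitreous carbon cathode, undivided cell, constant current, rt; 30 added by syringe pump to a final 2 mM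
Reagents that add atoms: none
Why: Proposed new method: cathodic reduction gives low-valent nickel(bipyridine), which inserts into the C10–I bond and also transfers an electron to the N-acyloxyphthalimide, whose fragmentation (loss of phthalimide anion and CO2) leaves the primary C9 radical; capture of that radical at the alkenylnickel centre and reductive elimination from trivalent nickel form C9–C10. The closest known reaction type is the intermolecular nickel-electrocatalytic decarboxylative alkenylation of redox-active esters with alkenyl halides, and its use to close a carbocycle is the untested part. Ring A closes by C(sp3)–C(sp2) reductive elimination from an eleven-membered nickelacycle, a ten-membered ring closure by radical capture at the tethered metal and not by radical addition to an alkene. No stereocentre is formed, since C9 is a CH2 and C4, C6, C7 and C8 are spectators, and the C1=C10 geometry (iodine cis to C2) is carried over because oxidative addition and reductive elimination retain alkene configuration. The step needs ring closure to beat dimerisation, hydrodeiodination, reduction of the radical, loss of the β-carboxylate and addition to the α-methylene lactone; slow addition at high dilution, the tethered alkenylnickel and the fact that attack on C13 or C11 would be 5-endo or 4-exo should secure this.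

Step 21
Reactants: 31 15-O-TBDPS macrocycle
Product: 32 methyl (1(10)E,4S,6R,7S,8R)-15-hydroxy-8-{[(2R)-2-methylbutanoyl]oxy}germacra-1(10),11(13)-dien-12,6-olid-14-oate (CNP0141952.4)
Conditions: HF·pyridine, THF, 0 °C to rt
Reagents that add atoms: none
Why: Fluoride cleavage of the primary TBDPS ether under acidic conditions leaves the α-methylene lactone, the enoate and the C8 ester untouched and releases the C15 hydroxyl.

**Compound list**

1 | (R)-5-oxotetrahydrofuran-2-carboxylic acid | O=C1CC[C@H](C(=O)O)O1 | starting material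
2 | (R)-5-(hydroxymethyl)dihydrofuran-2(3H)-one | O=C1CC[C@H](CO)O1 | intermediate
3 | (R)-5-[(trityloxy)methyl]dihydrofuran-2(3H)-one | O=C1CC[C@H](COC(c2ccccc2)(c2ccccc2)c2ccccc2)O1 | intermediate
4 | 1-[(3-iodopropoxy)methyl]-4-methoxybenzene | COc1ccc(COCCCI)cc1 | starting material
5 | lithium enolate of 3 | [Li]OC1=CC[C@H](COC(c2ccccc2)(c2ccccc2)c2ccccc2)O1 | intermediate
6 | (3S,5R)-3-{3-[(4-methoxybenzyl)oxy]propyl}-5-[(trityloxy)methyl]dihydrofuran-2(3H)-one | O=C1[C@@H](CCCOCc2ccc(OC)cc2)C[C@H](COC(c2ccccc2)(c2ccccc2)c2ccccc2)O1 | intermediate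
7 | (2R,4S)-4-(hydroxymethyl)-7-[(4-methoxybenzyl)oxy]-1-(trityloxy)heptan-2-ol | OC[C@@H](CCCOCc1ccc(OC)cc1)C[C@@H](O)COC(c1ccccc1)(c1ccccc1)c1ccccc1 | intermediate
8 | (2R,4S)-4-{[(tert-butyldiphenylsilyl)oxy]methyl}-7-[(4-methoxybenzyl)oxy]-1-(trityloxy)heptan-2-ol | CC(C)(C)[Si](OC[C@@H](CCCOCc1ccc(OC)cc1)C[C@@H](O)COC(c1ccccc1)(c1ccccc1)c1ccccc1)(c1ccccc1)c1ccccc1 | intermediate
9 | (2R,4S)-2-[(tert-butyldimethylsilyl)oxy]-4-{[(tert-butyldiphenylsilyl)oxy]methyl}-7-[(4-methoxybenzyl)oxy]-1-(trityloxy)heptane | CC(C)(C)[Si](OC[C@@H](CCCOCc1ccc(OC)cc1)C[C@@H](O[Si](C)(C)C(C)(C)C)COC(c1ccccc1)(c1ccccc1)c1ccccc1)(c1ccccc1)c1ccccc1 | intermediate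
10 | (2R,4S)-2-[(tert-butyldimethylsilyl)oxy]-4-{[(tert-butyldiphenylsilyl)oxy]methyl}-7-[(4-methoxybenzyl)oxy]heptan-1-ol | CC(C)(C)[Si](OC[C@@H](CCCOCc1ccc(OC)cc1)C[C@@H](O[Si](C)(C)C(C)(C)C)CO)(c1ccccc1)c1ccccc1 | intermediate
11 | (2R,4S)-2-[(tert-butyldimethylsilyl)oxy]-4-{[(tert-butyldiphenylsilyl)oxy]methyl}-7-[(4-methoxybenzyl)oxy]heptanal | CC(C)(C)[Si](OC[C@@H](CCCOCc1ccc(OC)cc1)C[C@@H](O[Si](C)(C)C(C)(C)C)C=O)(c1ccccc1)c1ccccc1 | intermediate
12 | methyl acrylate | C=CC(=O)OC | starting material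
13 | methyl (4R,6S)-4-[(tert-butyldimethylsilyl)oxy]-6-{[(tert-butyldiphenylsilyl)oxy]methyl}-3-hydroxy-9-[(4-methoxybenzyl)oxy]-2-methylidenenonanoate (C3 epimers) | CC(C)(C)[Si](OC[C@@H](CCCOCc1ccc(OC)cc1)C[C@@H](O[Si](C)(C)C(C)(C)C)C(O)C(=C)C(=O)OC)(c1ccccc1)c1ccccc1 | intermediate
14 | methyl (4R,6S)-6-{[(tert-butyldiphenylsilyl)oxy]methyl}-3,4-dihydroxy-9-[(4-methoxybenzyl)oxy]-2-methylidenenonanoate (C3 epimers) | CC(C)(C)[Si](OC[C@@H](CCCOCc1ccc(OC)cc1)C[C@@H](O)C(O)C(=C)C(=O)OC)(c1ccccc1)c1ccccc1 | intermediate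
15 | (5R)-5-[(2S)-2-{[(tert-butyldiphenylsilyl)oxy]methyl}-5-[(4-methoxybenzyl)oxy]pentyl]-4-hydroxy-3-methylidenedihydrofuran-2(3H)-one (C4 epimers) | C=C1C(=O)O[C@H](C[C@H](CCCOCc2ccc(OC)cc2)CO[Si](c2ccccc2)(c2ccccc2)C(C)(C)C)C1O | intermediate
16 | (5R)-3-(bromomethyl)-5-[(2S)-2-{[(tert-butyldiphenylsilyl)oxy]methyl}-5-[(4-methoxybenzyl)oxy]pentyl]furan-2(5H)-one | BrCC1=C[C@@H](C[C@H](CCCOCc2ccc(OC)cc2)CO[Si](c2ccccc2)(c2ccccc2)C(C)(C)C)OC1=O | intermediate
17 | 3-[(tert-butyldimethylsilyl)oxy]propanal | O=CCCO[Si](C)(C)C(C)(C)C | starting material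
18 | (4R,5R)-4-[(1S)-3-[(tert-butyldimethylsilyl)oxy]-1-hydroxypropyl]-5-[(2S)-2-{[(tert-butyldiphenylsilyl)oxy]methyl}-5-[(4-methoxybenzyl)oxy]pentyl]-3-methylidenedihydrofuran-2(3H)-one | COc1ccc(COCCC[C@H](CO[Si](c2ccccc2)(c2ccccc2)C(C)(C)C)C[C@H]2OC(=O)C(=C)[C@@H]2[C@@H](O)CCO[Si](C)(C)C(C)(C)C)cc1 | intermediate
19 | (R)-2-methylbutanoic acid | CC[C@@H](C)C(=O)O | starting material
20 | (1R)-3-[(tert-butyldimethylsilyl)oxy]-1-{(2R,3S)-2-[(2S)-2-{[(tert-butyldiphenylsilyl)oxy]methyl}-5-[(4-methoxybenzyl)oxy]pentyl]-4-methylidene-5-oxooxolan-3-yl}propyl (2R)-2-methylbutanoate | COc1ccc(COCCC[C@H](CO[Si](c2ccccc2)(c2ccccc2)C(C)(C)C)C[C@H]2OC(=O)C(=C)[C@@H]2[C@H](OC(=O)[C@H](C)CC)CCO[Si](C)(C)C(C)(C)C)cc1 | intermediate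
21 | (1R)-3-[(tert-butyldimethylsilyl)oxy]-1-{(2R,3S)-2-[(2S)-2-{[(tert-butyldiphenylsilyl)oxy]methyl}-5-hydroxypentyl]-4-methylidene-5-oxooxolan-3-yl}propyl (2R)-2-methylbutanoate | OCCC[C@H](CO[Si](c1ccccc1)(c1ccccc1)C(C)(C)C)C[C@H]1OC(=O)C(=C)[C@@H]1[C@H](OC(=O)[C@H](C)CC)CCO[Si](C)(C)C(C)(C)C | intermediate
22 | (1R)-3-[(tert-butyldimethylsilyl)oxy]-1-{(2R,3S)-2-[(2S)-2-{[(tert-butyldiphenylsilyl)oxy]methyl}-5-oxopentyl]-4-methylidene-5-oxooxolan-3-yl}propyl (2R)-2-methylbutanoate | O=CCC[C@H](CO[Si](c1ccccc1)(c1ccccc1)C(C)(C)C)C[C@H]1OC(=O)C(=C)[C@@H]1[C@H](OC(=O)[C@H](C)CC)CCO[Si](C)(C)C(C)(C)C | intermediate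
23 | methyl (triphenylphosphoranylidene)acetate | COC(=O)C=P(c1ccccc1)(c1ccccc1)c1ccccc1 | starting material
24 | methyl iodo(triphenylphosphoranylidene)acetate | COC(=O)C(I)=P(c1ccccc1)(c1ccccc1)c1ccccc1 | intermediate
25 | methyl (2Z,6S)-7-{(2R,3S)-3-[(1R)-3-[(tert-butyldimethylsilyl)oxy]-1-{[(2R)-2-methylbutanoyl]oxy}propyl]-4-methylidene-5-oxooxolan-2-yl}-6-{[(tert-butyldiphenylsilyl)oxy]methyl}-2-iodohept-2-enoate | COC(=O)/C(I)=C/CC[C@H](CO[Si](c1ccccc1)(c1ccccc1)C(C)(C)C)C[C@H]1OC(=O)C(=C)[C@@H]1[C@H](OC(=O)[C@H](C)CC)CCO[Si](C)(C)C(C)(C)C | intermediate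
26 | methyl (2Z,6S)-6-{[(tert-butyldiphenylsilyl)oxy]methyl}-7-{(2R,3S)-3-[(1R)-3-hydroxy-1-{[(2R)-2-methylbutanoyl]oxy}propyl]-4-methylidene-5-oxooxolan-2-yl}-2-iodohept-2-enoate | COC(=O)/C(I)=C/CC[C@H](CO[Si](c1ccccc1)(c1ccccc1)C(C)(C)C)C[C@H]1OC(=O)C(=C)[C@@H]1[C@H](OC(=O)[C@H](C)CC)CCO | intermediate
27 | methyl (2Z,6S)-6-{[(tert-butyldiphenylsilyl)oxy]methyl}-2-iodo-7-{(2R,3S)-3-[(1R)-1-{[(2R)-2-methylbutanoyl]oxy}-3-oxopropyl]-4-methylidene-5-oxooxolan-2-yl}hept-2-enoate | COC(=O)/C(I)=C/CC[C@H](CO[Si](c1ccccc1)(c1ccccc1)C(C)(C)C)C[C@H]1OC(=O)C(=C)[C@@H]1[C@H](OC(=O)[C@H](C)CC)CC=O | intermediate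
28 | (3R)-3-{(2R,3S)-2-[(2S,5Z)-2-{[(tert-butyldiphenylsilyl)oxy]methyl}-6-iodo-7-methoxy-7-oxohept-5-en-1-yl]-4-methylidene-5-oxooxolan-3-yl}-3-{[(2R)-2-methylbutanoyl]oxy}propanoic acid | COC(=O)/C(I)=C/CC[C@H](CO[Si](c1ccccc1)(c1ccccc1)C(C)(C)C)C[C@H]1OC(=O)C(=C)[C@@H]1[C@H](OC(=O)[C@H](C)CC)CC(=O)O | intermediate
29 | N-hydroxyphthalimide | O=C1c2ccccc2C(=O)N1O | starting material
30 | 1,3-dioxoisoindolin-2-yl (3R)-3-{(2R,3S)-2-[(2S,5Z)-2-{[(tert-butyldiphenylsilyl)oxy]methyl}-6-iodo-7-methoxy-7-oxohept-5-en-1-yl]-4-methylidene-5-oxooxolan-3-yl}-3-{[(2R)-2-methylbutanoyl]oxy}propanoate | COC(=O)/C(I)=C/CC[C@H](CO[Si](c1ccccc1)(c1ccccc1)C(C)(C)C)C[C@H]1OC(=O)C(=C)[C@@H]1[C@H](OC(=O)[C@H](C)CC)CC(=O)ON1C(=O)c2ccccc2C1=O | intermediate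
31 | methyl (1(10)E,4S,6R,7S,8R)-15-[(tert-butyldiphenylsilyl)oxy]-8-{[(2R)-2-methylbutanoyl]oxy}germacra-1(10),11(13)-dien-12,6-olid-14-oate | C=C1C(=O)O[C@@H]2C[C@@H](CO[Si](c3ccccc3)(c3ccccc3)C(C)(C)C)CC/C=C(/C(=O)OC)C[C@@H](OC(=O)[C@H](C)CC)[C@@H]12 | intermediate
32 | methyl (1(10)E,4S,6R,7S,8R)-15-hydroxy-8-{[(2R)-2-methylbutanoyl]oxy}germacra-1(10),11(13)-dien-12,6-olid-14-oate (CNP0141952.4) | C=C1C(=O)O[C@@H]2C[C@@H](CO)CC/C=C(/C(=O)OC)C[C@@H](OC(=O)[C@H](C)CC)[C@@H]12 | target

**Step count**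

Total steps: 21. Longest linear sequence: 21 steps (1 to 32); compounds 4, 12, 17, 19, 23 and 29 are bought.

**Steps most likely to fail**

1. Step 20 (proposed new method). What may go wrong: intermolecular coupling and oligomerisation instead of ring closure, hydrodeiodination of the alkenylnickel, reduction of the C9 radical to C–H, loss of the C8 carboxylate from an alkylnickel, or radical addition to the α-methylene lactone. Fallback with known chemistry, closing ring A at C1=C10 instead: it sets out from aldehyde 22. Takai–Lombardo methylenation (Zn, CH2Br2, TiCl4, THF) would turn the C1 aldehyde into the terminal alkene F1. HF·pyridine would then free the C16 alcohol F2, TEMPO/PhI(OAc)2 would give the acid F3, and DIC with 29 its N-acyloxyphthalimide F4. The established intermolecular nickel-electrocatalytic decarboxylative alkenylation of F4 with methyl 2-iodoacrylate F5 would form C9–C10 and give the diene F6. Ring-closing metathesis of F6 with the second-generation Hoveyda–Grubbs catalyst in dilute toluene would close the ten-membered ring and come back to the route at 31. The cis ring alkene needed here is the geometry metathesis usually favours in a ring of this size, and the α-methylene lactone is the less accessible of the two electron-poor 1,1-disubstituted alkenes.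

2. Step 13. What may go wrong: elimination of the activated C8 oxygen toward the allylic C7–H, incomplete substitution at the flanked secondary carbon with a weakly acidic aliphatic acid, or conjugate addition of free phosphine to the α-methylene lactone. Fallback: from 18, ClCH2SO2Cl and pyridine would give the chloromethanesulfonate F7. Displacement with CsO2CCH(CH3)C2H5 (from 19 and Cs2CO3) and 18-crown-6 in toluene would then give 20 with inversion, as a discrete sulfonate/carboxylate SN2 sequence without phosphine or azodicarboxylate.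

3. Step 9. What may go wrong: very slow addition to the hindered α-silyloxy aldehyde, with amine-induced epimerisation at C6 during the long reaction time. Fallback: from 11, hydroalumination of methyl propiolate with iBu2AlH in the presence of N-methylmorpholine N-oxide would generate the α-aluminated acrylate. This adds to the aldehyde at 0 °C without an amine base and gives 13 directly; no new compound is made.

**Further compounds**

F1 | step 20 | (1R)-1-{(2R,3S)-2-[(2S)-2-{[(tert-butyldiphenylsilyl)oxy]methyl}hex-5-en-1-yl]-4-methylidene-5-oxooxolan-3-yl}-3-[(tert-butyldimethylsilyl)oxy]propyl (2R)-2-methylbutanoate | C=CCC[C@H](CO[Si](c1ccccc1)(c1ccccc1)C(C)(C)C)C[C@H]1OC(=O)C(=C)[C@@H]1[C@H](OC(=O)[C@H](C)CC)CCO[Si](C)(C)C(C)(C)C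
F2 | step 20 | (1R)-1-{(2R,3S)-2-[(2S)-2-{[(tert-butyldiphenylsilyl)oxy]methyl}hex-5-en-1-yl]-4-methylidene-5-oxooxolan-3-yl}-3-hydroxypropyl (2R)-2-methylbutanoate | C=CCC[C@H](CO[Si](c1ccccc1)(c1ccccc1)C(C)(C)C)C[C@H]1OC(=O)C(=C)[C@@H]1[C@H](OC(=O)[C@H](C)CC)CCO
F3 | step 20 | (3R)-3-{(2R,3S)-2-[(2S)-2-{[(tert-butyldiphenylsilyl)oxy]methyl}hex-5-en-1-yl]-4-methylidene-5-oxooxolan-3-yl}-3-{[(2R)-2-methylbutanoyl]oxy}propanoic acid | C=CCC[C@H](CO[Si](c1ccccc1)(c1ccccc1)C(C)(C)C)C[C@H]1OC(=O)C(=C)[C@@H]1[C@H](OC(=O)[C@H](C)CC)CC(=O)O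
F4 | step 20 | 1,3-dioxoisoindolin-2-yl ester of F3 | C=CCC[C@H](CO[Si](c1ccccc1)(c1ccccc1)C(C)(C)C)C[C@H]1OC(=O)C(=C)[C@@H]1[C@H](OC(=O)[C@H](C)CC)CC(=O)ON1C(=O)c2ccccc2C1=O
F5 | step 20 | methyl 2-iodoacrylate | C=C(I)C(=O)OC
F6 | step 20 | methyl (4R)-4-{(2R,3S)-2-[(2S)-2-{[(tert-butyldiphenylsilyl)oxy]methyl}hex-5-en-1-yl]-4-methylidene-5-oxooxolan-3-yl}-2-methylidene-4-{[(2R)-2-methylbutanoyl]oxy}butanoate | C=CCC[C@H](CO[Si](c1ccccc1)(c1ccccc1)C(C)(C)C)C[C@H]1OC(=O)C(=C)[C@@H]1[C@H](OC(=O)[C@H](C)CC)CC(=C)C(=O)OC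
F7 | step 13 | (1S)-3-[(tert-butyldimethylsilyl)oxy]-1-{(2R,3S)-2-[(2S)-2-{[(tert-butyldiphenylsilyl)oxy]methyl}-5-[(4-methoxybenzyl)oxy]pentyl]-4-methylidene-5-oxooxolan-3-yl}propyl chloromethanesulfonate | COc1ccc(COCCC[C@H](CO[Si](c2ccccc2)(c2ccccc2)C(C)(C)C)C[C@H]2OC(=O)C(=C)[C@@H]2[C@@H](OS(=O)(=O)CCl)CCO[Si](C)(C)C(C)(C)C)cc1
F0 | step 9 | none | none
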